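**Strategy.** The twelve-membered diolide is disconnected at the ester O–C bond that joins the carboxyl oxygen of ring A (the benzene ring that keeps one aromatic C–H) to the methyl-bearing carbon beside ring B's benzylic carbinol. That O–CH(CH3) unit is a hydrogenated 1-alken-2-yl ester. One ruthenium-catalysed Markovnikov addition of the free ring A acid to a terminal propargylic alkyne on ring B therefore forms the hindered ester bond and closes the macrocycle without acyl activation. The precursor is an alkynyl seco acid: ring B's carboxyl already esterified by ring A's threo side chain, both benzylic carbinols as TBS ethers, all five phenols as benzyl ethers.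

Key step: step 20

Remark 1: ring B carries four ring oxygens, one more than ring A. Both rings are grown from 1, and the extra oxygen is introduced by lithiation–borylation–oxidation of bromide 4 (step 10).

Remark 2: each benzylic carbinol is silylated while its arene still carries bromine, and ring A's carboxyl is introduced only after the first ester bond exists (steps 17 and 18). A free carbinol beside an ortho carboxyl or ortho ester would otherwise close to a phthalide or a dihydroisocoumarin.

Remark 3: the two aldehydes are alkynylated by different catalyst systems. The mono-ortho-substituted ring A aldehyde 5 uses the BINOL–titanium/diethylzinc protocol. The doubly ortho-substituted, electron-rich ring B aldehyde 18 uses dimethylzinc with ProPhenol (2,6-bis{[2-(hydroxydiphenylmethyl)pyrrolidin-1-yl]methyl}-4-methylphenol), a dinuclear zinc catalyst that needs no titanium alkoxide.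

Remark 4: the facial sense of both alkynylations, of the CBS reduction and of the DuPhos hydrogenation is assigned by analogy with simpler substrates. The configuration would be checked after each of these steps and the antipodal ligand used if the sense proved opposite.

Step 1
Reactants: 1 methyl 3,5-dihydroxy-4-methoxybenzoate
Product: 2 methyl 3,5-bis(benzyloxy)-4-methoxybenzoate
Conditions: BnBr, K2CO3, DMF, 60 °C
Reagents that add atoms: benzyl bromide BrCc1ccccc1
Why: Williamson etherification of both phenols installs benzyl ethers that withstand every hydride and organolithium step and are removed together in the final hydrogenolysis.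

Step 2
Reactants: 2 methyl 3,5-bis(benzyloxy)-4-methoxybenzoate
Product: 3 [3,5-bis(benzyloxy)-4-methoxyphenyl]methanol
Conditions: LiAlH4, THF, 0 °C
Reagents that add atoms: none
Why: Hydride reduction of the ester to the benzylic alcohol leaves the aryl benzyl ethers untouched.

Step 3
Reactants: 3 [3,5-bis(benzyloxy)-4-methoxyphenyl]methanol
Product: 4 [3,5-bis(benzyloxy)-2-bromo-4-methoxyphenyl]methanol
Conditions: NBS (1.0 equiv), MeCN, 0 °C
Reagents that add atoms: N-bromosuccinimide O=C1CCC(=O)N1Br
Why: Electrophilic aromatic bromination goes to one of the two equivalent free positions, each ortho to one benzyloxy group and para to the other, as with 3,4,5-trialkoxybenzyl alcohols.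

Step 4
Reactants: 4 [3,5-bis(benzyloxy)-2-bromo-4-methoxyphenyl]methanol
Product: 5 3,5-bis(benzyloxy)-2-bromo-4-methoxybenzaldehyde
Conditions: MnO2, CH2Cl2, rt
Reagents that add atoms: none
Why: Activated MnO2 oxidises the benzylic alcohol selectively to the aldehyde without over-oxidation.

Step 5
Reactants: 5 3,5-bis(benzyloxy)-2-bromo-4-methoxybenzaldehyde; 6 trimethylsilylacetylene
Product: 8 (R)-1-[3,5-bis(benzyloxy)-2-bromo-4-methoxyphenyl]-3-(trimethylsilyl)prop-2-yn-1-ol, via ethyl(trimethylsilylethynyl)zinc 7 (not isolated)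
Conditions: 6, Et2Zn, Cy2NH (5 mol%), (R)-BINOL (20 mol%), Et2O, rt; Ti(OiPr)4 (50 mol%); then 5, rt; aq NH4Cl
Reagents that add atoms: none
Why: BINOL–titanium-promoted enantioselective alkynylzinc addition to an aromatic aldehyde, in which the (R)-BINOL–titanium complex is expected to expose the Re face so that ring A's benzylic centre is set as R while the aryl bromide stays inert to the zinc reagent.

Step 6
Reactants: 8 (R)-1-[3,5-bis(benzyloxy)-2-bromo-4-methoxyphenyl]-3-(trimethylsilyl)prop-2-yn-1-ol
Product: 9 (R)-tert-butyl{1-[3,5-bis(benzyloxy)-2-bromo-4-methoxyphenyl]-3-(trimethylsilyl)prop-2-yn-1-yloxy}dimethylsilane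
Conditions: TBSOTf, 2,6-lutidine, CH2Cl2, 0 °C
Reagents that add atoms: tert-butyldimethylsilyl triflate CC(C)(C)[Si](C)(C)OS(=O)(=O)C(F)(F)F
Why: Silylation of the hindered secondary carbinol with the silyl triflate protects the benzylic oxygen before a carboxyl is ever placed ortho to it.

Step 7
Reactants: 9 (R)-tert-butyl{1-[3,5-bis(benzyloxy)-2-bromo-4-methoxyphenyl]-3-(trimethylsilyl)prop-2-yn-1-yloxy}dimethylsilane
Product: 10 (R)-tert-butyl{1-[3,5-bis(benzyloxy)-2-bromo-4-methoxyphenyl]prop-2-yn-1-yloxy}dimethylsilane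
Conditions: K2CO3, MeOH, rt
Reagents that add atoms: none
Why: Base-mediated methanolysis cleaves the alkynyl C–Si bond selectively because the O-silyl ether is stable to carbonate in methanol.

Step 8
Reactants: 10 (R)-tert-butyl{1-[3,5-bis(benzyloxy)-2-bromo-4-methoxyphenyl]prop-2-yn-1-yloxy}dimethylsilane
Product: 11 (S)-1-[3,5-bis(benzyloxy)-2-bromo-4-methoxyphenyl]-1-[(tert-butyldimethylsilyl)oxy]propan-2-one
Conditions: Ph3PAuNTf2 (3 mol%), 1,4-dioxane/H2O (10:1), 60 °C
Reagents that add atoms: water O
Why: Gold-catalysed Markovnikov hydration of the terminal alkyne gives the methyl ketone under neutral conditions that spare the silyl ether and should not epimerise the α-silyloxy benzylic centre.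

Step 9
Reactants: 11 (S)-1-[3,5-bis(benzyloxy)-2-bromo-4-methoxyphenyl]-1-[(tert-butyldimethylsilyl)oxy]propan-2-one
Product: 12 (1S,2S)-1-[3,5-bis(benzyloxy)-2-bromo-4-methoxyphenyl]-1-[(tert-butyldimethylsilyl)oxy]propan-2-ol
Conditions: (R)-2-methyl-CBS-oxazaborolidine (0.2 equiv), BH3·SMe2, THF, −20 °C; MeOH
Reagents that add atoms: none
Why: Corey–Bakshi–Shibata reduction of a methyl ketone with a large α-branched partner, where the (R)-catalyst should give the (2S)-carbinol, the same threo isomer that Felkin–Anh attack anti to the silyloxy group favours, so catalyst and substrate control coincide and no free alkoxide is formed that could shift the silyl group.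

Step 10
Reactants: 4 [3,5-bis(benzyloxy)-2-bromo-4-methoxyphenyl]methanol
Product: 15 2,4-bis(benzyloxy)-6-(hydroxymethyl)-3-methoxyphenol, via dilithio species 13 (not isolated), via aryl boronate 14 (not isolated)
Conditions: n-BuLi (2.2 equiv), THF, −78 °C; B(OMe)3, −78 °C to rt; then 30% H2O2, aq NaOH, 0 °C
Reagents that add atoms: hydrogen peroxide OO
Why: Alcohol deprotonation, bromine–lithium exchange, borylation and oxidative C–B to C–O conversion replace bromine by the fourth ring oxygen of ring B, the exchange at −78 °C being faster than metalation of the benzyl ethers.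

Step 11
Reactants: 15 2,4-bis(benzyloxy)-6-(hydroxymethyl)-3-methoxyphenol
Product: 16 [2,3,5-tris(benzyloxy)-4-methoxyphenyl]methanol
Conditions: BnBr (1.05 equiv), K2CO3, acetone, reflux
Reagents that add atoms: benzyl bromide BrCc1ccccc1
Why: Carbonate ionises only the phenol, so the Williamson benzylation is selective over the benzylic alcohol.

Step 12
Reactants: 16 [2,3,5-tris(benzyloxy)-4-methoxyphenyl]methanol
Product: 17 2,3,5-tris(benzyloxy)-4-methoxybenzaldehyde
Conditions: MnO2, CH2Cl2, rt
Reagents that add atoms: none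
Why: Selective MnO2 oxidation of the benzylic alcohol gives the aldehyde.

Step 13
Reactants: 17 2,3,5-tris(benzyloxy)-4-methoxybenzaldehyde
Product: 18 2,3,5-tris(benzyloxy)-6-bromo-4-methoxybenzaldehyde
Conditions: NBS, DMF, 0 °C to rt
Reagents that add atoms: N-bromosuccinimide O=C1CCC(=O)N1Br
Why: Electrophilic bromination at the only free ring position, which is ortho and para to benzyloxy groups, installs the bromine that later becomes ring B's carboxyl.

Step 14
Reactants: 18 2,3,5-tris(benzyloxy)-6-bromo-4-methoxybenzaldehyde; 6 trimethylsilylacetylene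
Product: 20 (S)-1-[2,3,5-tris(benzyloxy)-6-bromo-4-methoxyphenyl]-3-(trimethylsilyl)prop-2-yn-1-ol, via methyl(trimethylsilylethynyl)zinc 19 (not isolated)
Conditions: 6 (3 equiv), Me2Zn (3 equiv), (S,S)-ProPhenol (10 mol%), Ph3P=O (20 mol%), toluene, 0 °C, 1 h; then 18, 4 °C; aq NH4Cl
Reagents that add atoms: none
Why: Dinuclear zinc–ProPhenol-catalysed enantioselective alkynylation of an aryl aldehyde, in which dimethylzinc metalates the alkyne and the chiral bimetallic pocket binds the aldehyde and is expected, with the (S,S)-ligand, to deliver the alkynyl group to the Si face and set ring B's benzylic centre as S; the slow uncatalysed addition to an electron-rich, ortho-substituted benzaldehyde favours the catalysed path, and doing this on the bromo aldehyde, before a carboxyl exists, excludes phthalide formation by the new alkoxide.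

Step 15
Reactants: 20 (S)-1-[2,3,5-tris(benzyloxy)-6-bromo-4-methoxyphenyl]-3-(trimethylsilyl)prop-2-yn-1-ol
Product: 21 (S)-tert-butyl{1-[2,3,5-tris(benzyloxy)-6-bromo-4-methoxyphenyl]-3-(trimethylsilyl)prop-2-yn-1-yloxy}dimethylsilane
Conditions: TBSOTf, 2,6-lutidine, CH2Cl2, 0 °C
Reagents that add atoms: tert-butyldimethylsilyl triflate CC(C)(C)[Si](C)(C)OS(=O)(=O)C(F)(F)F
Why: Silyl triflate protection of the hindered propargylic carbinol blocks lactonisation once the ortho carboxyl is introduced.

Step 16
Reactants: 21 (S)-tert-butyl{1-[2,3,5-tris(benzyloxy)-6-bromo-4-methoxyphenyl]-3-(trimethylsilyl)prop-2-yn-1-yloxy}dimethylsilane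
Product: 23 2,4,5-tris(benzyloxy)-6-[(1R)-1-[(tert-butyldimethylsilyl)oxy]-3-(trimethylsilyl)prop-2-yn-1-yl]-3-methoxybenzoic acid, via aryllithium 22 (not isolated)
Conditions: n-BuLi (1.1 equiv), THF, −78 °C, 10 min; CO2 (g); cold dilute HCl to pH 3
Reagents that add atoms: carbon dioxide O=C=O
Why: Bromine–lithium exchange and carboxylation of the aryllithium work here because the carbinol is silylated, the alkyne is C-silylated and has no acidic proton, and the short contact time at −78 °C keeps retro-Brook silyl migration and benzyl ether metalation from competing (the stereocentre is unchanged, its descriptor becomes R only because the silylalkynyl group now outranks the arene).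

Step 17
Reactants: 23 2,4,5-tris(benzyloxy)-6-[(1R)-1-[(tert-butyldimethylsilyl)oxy]-3-(trimethylsilyl)prop-2-yn-1-yl]-3-methoxybenzoic acid; 12 (1S,2S)-1-[3,5-bis(benzyloxy)-2-bromo-4-methoxyphenyl]-1-[(tert-butyldimethylsilyl)oxy]propan-2-ol
Product: 25 (1S,2S)-1-[3,5-bis(benzyloxy)-2-bromo-4-methoxyphenyl]-1-[(tert-butyldimethylsilyl)oxy]propan-2-yl 2,4,5-tris(benzyloxy)-6-[(1R)-1-[(tert-butyldimethylsilyl)oxy]-3-(trimethylsilyl)prop-2-yn-1-yl]-3-methoxybenzoate, via acid chloride 24 (not isolated)
Conditions: 23, 1-chloro-N,N,2-trimethylprop-1-en-1-amine, CH2Cl2, 0 °C to rt; then 12, Et3N, DMAP, toluene, 50 °C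
Reagents that add atoms: none
Why: DMAP-catalysed acylation of the secondary alcohol by the acid chloride, made under neutral conditions with Ghosez's reagent, proceeds with retention at the carbinol, and because ring A still carries bromine in place of its carboxyl the alcohol has no ester to lactonise onto.

Step 18
Reactants: 25 (1S,2S)-1-[3,5-bis(benzyloxy)-2-bromo-4-methoxyphenyl]-1-[(tert-butyldimethylsilyl)oxy]propan-2-yl 2,4,5-tris(benzyloxy)-6-[(1R)-1-[(tert-butyldimethylsilyl)oxy]-3-(trimethylsilyl)prop-2-yn-1-yl]-3-methoxybenzoate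
Product: 27 2,4-bis(benzyloxy)-6-[(1S,2S)-1-[(tert-butyldimethylsilyl)oxy]-2-({2,4,5-tris(benzyloxy)-6-[(1R)-1-[(tert-butyldimethylsilyl)oxy]-3-(trimethylsilyl)prop-2-yn-1-yl]-3-methoxybenzoyl}oxy)propyl]-3-methoxybenzoic acid, via aryllithium 26 (not isolated)
Conditions: t-BuLi (2.1 equiv), THF/Et2O, −100 °C, 5 min; CO2 (g), −100 to −40 °C; cold dilute HCl to pH 3
Reagents that add atoms: carbon dioxide O=C=O
Why: Low-temperature bromine–lithium exchange followed by carboxylation (Parham-type conditions) should outrun addition to the ester, whose carbonyl is shielded by two ortho substituents, and the alkyne is still C-silylated so that no acetylide is carboxylated.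

Step 19
Reactants: 27 2,4-bis(benzyloxy)-6-[(1S,2S)-1-[(tert-butyldimethylsilyl)oxy]-2-({2,4,5-tris(benzyloxy)-6-[(1R)-1-[(tert-butyldimethylsilyl)oxy]-3-(trimethylsilyl)prop-2-yn-1-yl]-3-methoxybenzoyl}oxy)propyl]-3-methoxybenzoic acid
Product: 28 2,4-bis(benzyloxy)-6-[(1S,2S)-1-[(tert-butyldimethylsilyl)oxy]-2-({2,4,5-tris(benzyloxy)-6-[(1S)-1-[(tert-butyldimethylsilyl)oxy]prop-2-yn-1-yl]-3-methoxybenzoyl}oxy)propyl]-3-methoxybenzoic acid
Conditions: K2CO3, MeOH/THF, rt; dilute acid to pH 3
Reagents that add atoms: none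
Why: Methanolic carbonate removes the alkynyl silyl group while the di-ortho-substituted benzoate ester resists methanolysis and the O-silyl ethers persist (the propargylic descriptor returns to S by priority change only).

Step 20
Reactants: 28 2,4-bis(benzyloxy)-6-[(1S,2S)-1-[(tert-butyldimethylsilyl)oxy]-2-({2,4,5-tris(benzyloxy)-6-[(1S)-1-[(tert-butyldimethylsilyl)oxy]prop-2-yn-1-yl]-3-methoxybenzoyl}oxy)propyl]-3-methoxybenzoic acid
Product: 29 twelve-membered pentabenzyl bis-TBS diolide with an exocyclic methylene on the enol ester carbon that links ring A's ester oxygen to ring B's (R)-silyloxy carbon (ring A side chain S,S)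
Conditions: [Ru(p-cymene)Cl2]2 (5 mol%), P(2-furyl)3 (10 mol%), Na2CO3 (10 mol%), toluene, 2 mM, 60 °C, slow addition of 28 by syringe pump
Reagents that add atoms: none
Why: Proposed new method: the ruthenium carboxylate formed from 28 binds the terminal alkyne as a π-complex, the ring A carboxylate oxygen attacks the internal alkyne carbon, and the resulting vinyl–ruthenium bond is protonated by further acid to release the 1-alken-2-yl ester. The closest known chemistry is the intermolecular ruthenium-catalysed Markovnikov addition of carboxylic acids to terminal alkynes and the cycloisomerisation of alkynoic acids to small enol lactones; a twelve-membered closure of this kind is untested. The ring closes in a 12-exo-dig mode, so the new C=C becomes an exocyclic methylene, and no stereocentre is created. The step needs Markovnikov over anti-Markovnikov addition, which the weakly donating furylphosphine with carbonate base should secure by disfavouring the vinylidene pathway, and ring closure over oligomerisation, which high dilution and the compact seco acid (two ortho-disubstituted benzoate units joined by a two-carbon threo linker) favour. The hindered benzoic acid reacts as a nucleophile, so the shielding that defeats acyl activation is no obstacle, and ruthenium is preferred over cationic gold because the neighbouring ring B ester carbonyl is then less likely to capture the activated alkyne.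

Step 21
Reactants: 29 twelve-membered pentabenzyl bis-TBS diolide enol ester
Product: 30 pentabenzyl bis-TBS diolide with the new methyl carbinol R (ring B side chain R,R; ring A side chain S,S)
Conditions: [Rh(cod)((R,R)-Et-DuPhos)]BF4 (5 mol%), H2 (10 bar), CH2Cl2/MeOH, rt
Reagents that add atoms: none
Why: Rhodium–bisphosphine asymmetric hydrogenation of an enol ester, in which alkene and acyl oxygen chelate the metal, should with the (R,R)-ligand add hydrogen to the face that gives the (R)-methyl carbinol, threo to the neighbouring silyloxy centre, by analogy with open-chain 1-alken-2-yl esters, and aryl benzyl ethers are inert to this catalyst.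

Step 22
Reactants: 30 pentabenzyl bis-TBS diolide
Product: 31 bis-TBS ether of the target (both benzylic oxygens silylated, five free phenols)
Conditions: H2 (1 atm), 10% Pd/C, EtOAc/THF, rt
Reagents that add atoms: none
Why: Hydrogenolysis removes the five aryl benzyl ethers, while the benzylic carbinols are silyl ethers and both ester oxygens sit on non-benzylic carbons, so no skeletal C–O bond is cleaved.

Step 23
Reactants: 31 bis-TBS ether of the target
Product: 32 CNP0086623.3
Conditions: HF·pyridine, pyridine, THF, 0 °C to rt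
Reagents that add atoms: none
Why: Buffered fluoride desilylation frees both benzylic carbinols under mildly acidic conditions, avoiding the base that would invite acyl migration or phthalide formation in the salicylate-type diolide.

**Compound list**

1 | methyl 3,5-dihydroxy-4-methoxybenzoate | COC(=O)c1cc(O)c(OC)c(O)c1 | starting material
2 | methyl 3,5-bis(benzyloxy)-4-methoxybenzoate | COC(=O)c1cc(OCc2ccccc2)c(OC)c(OCc2ccccc2)c1 | intermediate
3 | [3,5-bis(benzyloxy)-4-methoxyphenyl]methanol | OCc1cc(OCc2ccccc2)c(OC)c(OCc2ccccc2)c1 | intermediate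
4 | [3,5-bis(benzyloxy)-2-bromo-4-methoxyphenyl]methanol | OCc1cc(OCc2ccccc2)c(OC)c(OCc2ccccc2)c1Br | intermediate
5 | 3,5-bis(benzyloxy)-2-bromo-4-methoxybenzaldehyde | O=Cc1cc(OCc2ccccc2)c(OC)c(OCc2ccccc2)c1Br | intermediate
6 | trimethylsilylacetylene | C#C[Si](C)(C)C | starting material
7 | ethyl(trimethylsilylethynyl)zinc (not isolated) | CC[Zn]C#C[Si](C)(C)C | intermediate
8 | (R)-1-[3,5-bis(benzyloxy)-2-bromo-4-methoxyphenyl]-3-(trimethylsilyl)prop-2-yn-1-ol | O[C@H](C#C[Si](C)(C)C)c1cc(OCc2ccccc2)c(OC)c(OCc2ccccc2)c1Br | intermediate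
9 | TBS ether of 8 (R) | CC(C)(C)[Si](C)(C)O[C@H](C#C[Si](C)(C)C)c1cc(OCc2ccccc2)c(OC)c(OCc2ccccc2)c1Br | intermediate
10 | terminal alkyne from 9 (R) | CC(C)(C)[Si](C)(C)O[C@H](C#C)c1cc(OCc2ccccc2)c(OC)c(OCc2ccccc2)c1Br | intermediate
11 | (S)-1-[3,5-bis(benzyloxy)-2-bromo-4-methoxyphenyl]-1-[(tert-butyldimethylsilyl)oxy]propan-2-one | CC(C)(C)[Si](C)(C)O[C@H](C(C)=O)c1cc(OCc2ccccc2)c(OC)c(OCc2ccccc2)c1Br | intermediate
12 | (1S,2S)-1-[3,5-bis(benzyloxy)-2-bromo-4-methoxyphenyl]-1-[(tert-butyldimethylsilyl)oxy]propan-2-ol | C[C@H](O)[C@@H](O[Si](C)(C)C(C)(C)C)c1cc(OCc2ccccc2)c(OC)c(OCc2ccccc2)c1Br | intermediate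
13 | dilithio species: lithium [3,5-bis(benzyloxy)-2-lithio-4-methoxyphenyl]methanolate (not isolated) | [Li]OCc1cc(OCc2ccccc2)c(OC)c(OCc2ccccc2)c1[Li] | intermediate
14 | aryl boronate: dimethyl {4,6-bis(benzyloxy)-2-[(lithiooxy)methyl]-5-methoxyphenyl}boronate (not isolated) | [Li]OCc1cc(OCc2ccccc2)c(OC)c(OCc2ccccc2)c1B(OC)OC | intermediate
15 | 2,4-bis(benzyloxy)-6-(hydroxymethyl)-3-methoxyphenol | OCc1cc(OCc2ccccc2)c(OC)c(OCc2ccccc2)c1O | intermediate
16 | [2,3,5-tris(benzyloxy)-4-methoxyphenyl]methanol | OCc1cc(OCc2ccccc2)c(OC)c(OCc2ccccc2)c1OCc1ccccc1 | intermediate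
17 | 2,3,5-tris(benzyloxy)-4-methoxybenzaldehyde | O=Cc1cc(OCc2ccccc2)c(OC)c(OCc2ccccc2)c1OCc1ccccc1 | intermediate
18 | 2,3,5-tris(benzyloxy)-6-bromo-4-methoxybenzaldehyde | O=Cc1c(Br)c(OCc2ccccc2)c(OC)c(OCc2ccccc2)c1OCc1ccccc1 | intermediate
19 | methyl(trimethylsilylethynyl)zinc (not isolated) | C[Zn]C#C[Si](C)(C)C | intermediate
20 | (S)-1-[2,3,5-tris(benzyloxy)-6-bromo-4-methoxyphenyl]-3-(trimethylsilyl)prop-2-yn-1-ol | O[C@@H](C#C[Si](C)(C)C)c1c(OCc2ccccc2)c(OCc2ccccc2)c(OC)c(OCc2ccccc2)c1Br | intermediate
21 | TBS ether of 20 (S) | CC(C)(C)[Si](C)(C)O[C@@H](C#C[Si](C)(C)C)c1c(OCc2ccccc2)c(OCc2ccccc2)c(OC)c(OCc2ccccc2)c1Br | intermediate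
22 | aryllithium from 21 (not isolated) | CC(C)(C)[Si](C)(C)O[C@@H](C#C[Si](C)(C)C)c1c(OCc2ccccc2)c(OCc2ccccc2)c(OC)c(OCc2ccccc2)c1[Li] | intermediate
23 | ring B acid: 2,4,5-tris(benzyloxy)-6-[(1R)-1-[(tert-butyldimethylsilyl)oxy]-3-(trimethylsilyl)prop-2-yn-1-yl]-3-methoxybenzoic acid | CC(C)(C)[Si](C)(C)O[C@@H](C#C[Si](C)(C)C)c1c(OCc2ccccc2)c(OCc2ccccc2)c(OC)c(OCc2ccccc2)c1C(=O)O | intermediate
24 | acid chloride of 23 (not isolated) | CC(C)(C)[Si](C)(C)O[C@@H](C#C[Si](C)(C)C)c1c(OCc2ccccc2)c(OCc2ccccc2)c(OC)c(OCc2ccccc2)c1C(Cl)=O | intermediate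
25 | bromo diester: ester of acid 23 with alcohol 12 (ring A side chain 1S,2S; ring B propargylic centre as in 23) | C[Si](C)(C)C#C[C@H](O[Si](C)(C)C(C)(C)C)c1c(OCc2ccccc2)c(OCc2ccccc2)c(OC)c(OCc2ccccc2)c1C(=O)O[C@@H](C)[C@@H](O[Si](C)(C)C(C)(C)C)c1cc(OCc2ccccc2)c(OC)c(OCc2ccccc2)c1Br | intermediate
26 | aryllithium from 25 (not isolated) | C[Si](C)(C)C#C[C@H](O[Si](C)(C)C(C)(C)C)c1c(OCc2ccccc2)c(OCc2ccccc2)c(OC)c(OCc2ccccc2)c1C(=O)O[C@@H](C)[C@@H](O[Si](C)(C)C(C)(C)C)c1cc(OCc2ccccc2)c(OC)c(OCc2ccccc2)c1[Li] | intermediate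
27 | C-silylated alkynyl seco acid (ring A carboxyl free) | C[Si](C)(C)C#C[C@H](O[Si](C)(C)C(C)(C)C)c1c(OCc2ccccc2)c(OCc2ccccc2)c(OC)c(OCc2ccccc2)c1C(=O)O[C@@H](C)[C@@H](O[Si](C)(C)C(C)(C)C)c1cc(OCc2ccccc2)c(OC)c(OCc2ccccc2)c1C(=O)O | intermediate
28 | alkynyl seco acid, precursor of the key step (terminal alkyne, propargylic centre S, ring A side chain 1S,2S) | C#C[C@H](O[Si](C)(C)C(C)(C)C)c1c(OCc2ccccc2)c(OCc2ccccc2)c(OC)c(OCc2ccccc2)c1C(=O)O[C@@H](C)[C@@H](O[Si](C)(C)C(C)(C)C)c1cc(OCc2ccccc2)c(OC)c(OCc2ccccc2)c1C(=O)O | intermediate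
29 | twelve-membered diolide enol ester with exocyclic methylene | COc1c(OCc3ccccc3)cc2c(c1OCc1ccccc1)C(=O)OC(=C)[C@H](O[Si](C)(C)C(C)(C)C)c1c(OCc3ccccc3)c(OCc3ccccc3)c(OC)c(OCc3ccccc3)c1C(=O)O[C@@H](C)[C@H]2O[Si](C)(C)C(C)(C)C | intermediate
30 | pentabenzyl bis-TBS diolide (ring B side chain R,R; ring A side chain S,S) | COc1c(OCc3ccccc3)cc2c(c1OCc1ccccc1)C(=O)O[C@H](C)[C@H](O[Si](C)(C)C(C)(C)C)c1c(OCc3ccccc3)c(OCc3ccccc3)c(OC)c(OCc3ccccc3)c1C(=O)O[C@@H](C)[C@H]2O[Si](C)(C)C(C)(C)C | intermediate
31 | bis-TBS ether of the target | COc1c(O)cc2c(c1O)C(=O)O[C@H](C)[C@H](O[Si](C)(C)C(C)(C)C)c1c(O)c(O)c(OC)c(O)c1C(=O)O[C@@H](C)[C@H]2O[Si](C)(C)C(C)(C)C | intermediate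
32 | CNP0086623.3 | COc1c(O)cc2c(c1O)C(=O)O[C@H](C)[C@H](O)c1c(O)c(O)c(OC)c(O)c1C(=O)O[C@@H](C)[C@H]2O | target

**Step count.** Total: 23 steps. Longest linear sequence: 17 steps (steps 1–3 and 10–23).

**Steps most likely to fail**

1. Step 20 (the proposed new method). Oligomerisation may outpace ring closure, addition may go anti-Markovnikov through a vinylidene to give a thirteen-membered (Z)-enol lactone, or the ring B ester carbonyl may capture the activated alkyne. Fallback: the methyl carbinol is made before ring closure and the ring is closed by Mitsunobu lactonisation, in which the hindered ring A acid again acts as the nucleophile. The fallback sets out from 28. Allyl bromide and KHCO3 in DMF give the allyl ester of the seco acid F1. Ph3PAuNTf2-catalysed hydration of the alkyne gives the methyl ketone F2. (R)-2-methyl-CBS-oxazaborolidine with catecholborane then reduces the ketone under catalyst control, against the substrate's threo bias, to the (S)-methyl carbinol allyl ester F3. Pd(PPh3)4 with morpholine removes the allyl group to give the seco hydroxy acid F4. PPh3 and DIAD in toluene at high dilution close the lactone with inversion, and the route is rejoined at 30 (steps 20 and 21 are bypassed).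

2. Step 21. Facial selectivity may be poor, or the catalyst may not turn over, because the twisted, hindered aroyl carbonyl chelates rhodium badly and the ring conformation may oppose the ligand. Fallback: the enol ester is used as a masked ketone. The fallback sets out from 29. LiOH with H2O2 in THF/H2O at 0 °C cleaves only the enol ester, the alkyl benzoate being far less reactive, and gives the seco keto acid F5. CBS reduction with (R)-2-methyl-CBS-oxazaborolidine and catecholborane, which spares the carboxylic acid, gives the seco hydroxy acid F4, the compound also reached in the fallback for step 20. Mitsunobu lactonisation with inversion returns to 30.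

3. Step 18. The aryllithium or t-BuLi may add to the ester before carbon dioxide arrives, a benzyl ether may be metalated, or the ortho silyl group may migrate from oxygen to carbon. Fallback: ring A's carboxyl is installed early, as for ring B, and the first ester bond is made with the acid as nucleophile by the intermolecular, precedented form of alkyne hydro-acyloxylation; this also avoids the hindered acylation of step 17. The fallback sets out from 9 and acid 23. n-BuLi at −78 °C followed by allyl chloroformate gives the ring A allyl ester with C-silylated alkyne F6. K2CO3 in MeOH gives the ring A allyl ester with terminal alkyne F7. [Ru(p-cymene)Cl2]2, P(2-furyl)3 and Na2CO3 in toluene add acid 23 in the Markovnikov sense to give the open-chain enol ester F8. Pd(PPh3)4 with morpholine gives the open-chain enol ester with free ring A carboxyl F9. [Rh(cod)((S,S)-Et-DuPhos)]BF4 under H2 should reduce the chelating enol ester to the (S)-methyl carbinol faster than it touches the hindered silyl-capped alkyne, and the route is rejoined at 27 (steps 7–9, 17 and 18 are bypassed).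

**Further compounds**

F1 | step 20 | allyl ester of seco acid 28 | C#C[C@H](O[Si](C)(C)C(C)(C)C)c1c(OCc2ccccc2)c(OCc2ccccc2)c(OC)c(OCc2ccccc2)c1C(=O)O[C@@H](C)[C@@H](O[Si](C)(C)C(C)(C)C)c1cc(OCc2ccccc2)c(OC)c(OCc2ccccc2)c1C(=O)OCC=C
F2 | step 20 | methyl ketone from hydration of F1 | CC(=O)[C@H](O[Si](C)(C)C(C)(C)C)c1c(OCc2ccccc2)c(OCc2ccccc2)c(OC)c(OCc2ccccc2)c1C(=O)O[C@@H](C)[C@@H](O[Si](C)(C)C(C)(C)C)c1cc(OCc2ccccc2)c(OC)c(OCc2ccccc2)c1C(=O)OCC=C
F3 | step 20 | (S)-methyl carbinol allyl ester (ring B side chain 1R,2S) | C[C@H](O)[C@H](O[Si](C)(C)C(C)(C)C)c1c(OCc2ccccc2)c(OCc2ccccc2)c(OC)c(OCc2ccccc2)c1C(=O)O[C@@H](C)[C@@H](O[Si](C)(C)C(C)(C)C)c1cc(OCc2ccccc2)c(OC)c(OCc2ccccc2)c1C(=O)OCC=C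
F4 | step 20 | seco hydroxy acid (ring B side chain 1R,2S; ring A carboxyl free) | C[C@H](O)[C@H](O[Si](C)(C)C(C)(C)C)c1c(OCc2ccccc2)c(OCc2ccccc2)c(OC)c(OCc2ccccc2)c1C(=O)O[C@@H](C)[C@@H](O[Si](C)(C)C(C)(C)C)c1cc(OCc2ccccc2)c(OC)c(OCc2ccccc2)c1C(=O)O
F5 | step 21 | seco keto acid from cleavage of the enol ester of 29 | CC(=O)[C@H](O[Si](C)(C)C(C)(C)C)c1c(OCc2ccccc2)c(OCc2ccccc2)c(OC)c(OCc2ccccc2)c1C(=O)O[C@@H](C)[C@@H](O[Si](C)(C)C(C)(C)C)c1cc(OCc2ccccc2)c(OC)c(OCc2ccccc2)c1C(=O)O
F6 | step 18 | ring A allyl ester with C-silylated alkyne (propargylic centre as in 9) | CC(C)(C)[Si](C)(C)O[C@H](C#C[Si](C)(C)C)c1cc(OCc2ccccc2)c(OC)c(OCc2ccccc2)c1C(=O)OCC=C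
F7 | step 18 | ring A allyl ester with terminal alkyne | CC(C)(C)[Si](C)(C)O[C@H](C#C)c1cc(OCc2ccccc2)c(OC)c(OCc2ccccc2)c1C(=O)OCC=C
F8 | step 18 | open-chain enol ester of acid 23 with alkyne F7 (allyl ester) | C[Si](C)(C)C#C[C@H](O[Si](C)(C)C(C)(C)C)c1c(OCc2ccccc2)c(OCc2ccccc2)c(OC)c(OCc2ccccc2)c1C(=O)OC(=C)[C@@H](O[Si](C)(C)C(C)(C)C)c1cc(OCc2ccccc2)c(OC)c(OCc2ccccc2)c1C(=O)OCC=C
F9 | step 18 | open-chain enol ester with free ring A carboxyl | C[Si](C)(C)C#C[C@H](O[Si](C)(C)C(C)(C)C)c1c(OCc2ccccc2)c(OCc2ccccc2)c(OC)c(OCc2ccccc2)c1C(=O)OC(=C)[C@@H](O[Si](C)(C)C(C)(C)C)c1cc(OCc2ccccc2)c(OC)c(OCc2ccccc2)c1C(=O)O
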